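70.0% is the number to carry through this flask: it is the ligand budget, the incoming ligand charged as a share of the starting complex charged, in the same percent as the readings.

all flasks: starting complex 0.50 M (fed, over 1.0 h)
- Friday's: incoming ligand 0.35 M; leaving ligand 2.5 M; the very flask that is asked about, followed so far
- flask: incoming ligand 0.350 M; leaving ligand 2.50 M; time 15 d

Friday's run (percent of the starting complex charged)

| time / h | starting complex / % | side product / % |
|---|---|---|
| 2.50 | 71.2 | 3.6 |
| 4.00 | 61.9 | 8.1 |
| 6.00 | 56.1 | 13.9 |
| 10.0 | 50.9 | 22.4 |
| 20.0 | 47.8 | 32.8 |
| 30.0 | 46.9 | 34.8 |

(scatter of a reading: 0.3 percentage points)

- how much of the starting complex has reacted by 15 d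
- how much side product there is at 15 d, in percent of the starting complex charged

Take it that each side product holds one incoming ligand, that the unseen rest of the reacted complex ends with two, and that the budget is used up by 15 d. The two balances then give:

side product = 2 × conversion − budget

Now go through what this needs. The dosing time of 1.0 h is short against 15 d and stands in neither balance, and neither does the leaving ligand. In that line, with the other term held, a point on the budget moves the side product by one point, but a point on the conversion moves it by 2, so the conversion has to be known well. Between the last two readings of Friday's run it moved by 0.9 percentage points, and at 30.0 h it reads:

conversion = 53.1%, so side product = 36.2%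

That is 1.4 points above the reading at 30.0 h. Put this first answer back in: I read that excess as material holding one ligand on its way to side product, which takes no further starting complex, so the conversion stays and the second round returns the same figures.

The forecast gives 53.4% and 35.6%, a little away from my figures, on the ground that “the flask should be at full equilibrium”. The flask gives 53.0% and 36.1%.

    leaving ligand + complex with one exchanged → side product (k = 1.62 × 10⁻⁵ /M/s)
    complex with one exchanged + incoming ligand → leaving ligand + complex with two exchanged (k = 3.07 × 10⁻⁴ /M/s)
    starting complex + incoming ligand → leaving ligand + complex with one exchanged (k = 1.89 × 10⁻⁴ /M/s)

In this flask the conversion stopped at 53.0% because the incoming ligand, the limiting reagent, was used up, with 0% of its charge left at 15.0 d, and the same run with that using up taken away reaches 100%. Budget less conversion, 17.0%, is the complex with two exchanged, 17.0%. In the neighbour flask with 0.21 M of incoming ligand the budget is 42.0%, so its conversion of 34.8% gives 27.6% by the same line, and that flask holds 27.5% of side product.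

Readings and results are simulated with constants of no real substance; scatter was added.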